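**Retrosynthetic overview**
- C3: the propargylic bromide comes from the threo propargylic alcohol (SN2 bromination), made last from a ring‑A aldehyde and ethynylmagnesium bromide.
- Ring B (formed second): 5‑endo bromoetherification of a (Z)‑homoallylic alcohol (C12–OH onto C9=C10) sets C9 and C10.
- C9=C10: Z‑Wittig between the ring‑A aldehyde and a C10–C15 phosphonium salt that already carries C12–O and C13–Br (from asymmetric alkoxyallylation of propanal).
- Ring A (formed first, key step): singlet‑oxygen dearomatisation of a 2‑(2‑hydroxyalkyl)furan, then oxa‑Michael closure; the four furan carbons become C6–C9 (C6 ketone, C9 aldehyde).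
- Furan plus (R)‑glycidyl trityl ether supply C3–C9.

Assumption: the target is the (3S,4R,6R,7R,9S,10S,12S,13R) isomer encoded in the SMILES, numbered C1 (alkyne CH) to C15 (methyl), ring A = O/C4–C7, ring B = O/C9–C12; (R)‑glycidyl trityl ether, allyl methoxymethyl ether, (+)‑B‑methoxydiisopinocampheylborane and ethynylmagnesium bromide are taken as purchasable.

**Step 1**
Reactants: 1 furan; 2 (R)-2-[(trityloxy)methyl]oxirane
Product: 4 (R)-1-(furan-2-yl)-3-(trityloxy)propan-2-ol, via 2-furyllithium 3 (not isolated)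
Conditions: n-BuLi, THF, 0 °C; then 2, 0 °C to rt; H2O
Reagents that add atoms: none
Why: α‑Lithiation of furan gives 3, which opens the epoxide at its terminal carbon (SN2 epoxide opening), so C4 keeps the (R) configuration of 2.

**Step 2**
Reactants: 4 (R)-1-(furan-2-yl)-3-(trityloxy)propan-2-ol
Product: 7 2-[(2R,5R)-3-oxo-5-[(trityloxy)methyl]oxolan-2-yl]acetaldehyde, via furan endoperoxide 5 (not isolated), via (Z)-4-oxo-2-enal 6 (not isolated)
Conditions: O2, 5,10,15,20-tetraphenylporphyrin (cat.), visible light, CH2Cl2, −78 °C; Me2S, −78 °C to rt; then Et3N (cat.), CH2Cl2, rt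
Reagents that add atoms: dioxygen, O=O
Why: Proposed new method: [4+2] addition of singlet oxygen to the furan gives 5, Me2S reduction unmasks the (Z)-4-oxo-2-enal 6, and the C4 hydroxyl closes ring A by 5‑exo oxa‑Michael addition at C7 (activated by the C9 aldehyde), with reversible addition and C7 epimerisation expected to favour the 2,5‑cis ketone (both substituents pseudo‑equatorial); the closest known reaction type is the singlet‑oxygen oxidation/oxa‑Michael cyclisation of 5‑alkyl‑2‑(2‑hydroxyalkyl)furans to 3‑oxotetrahydrofurans, extended here to a furan with a free 5‑position so that C9 emerges as an aldehyde.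

**Step 3**
Reactants: 8 allyl methoxymethyl ether; 9 propanal
Product: 12 (3S,4S)-4-(methoxymethoxy)hex-5-en-3-ol, via oxyallyllithium 10 (not isolated), via allylborane 11 (not isolated)
Conditions: 8, s-BuLi, THF, −78 °C; (+)-B-methoxydiisopinocampheylborane; BF3·OEt2; 9, −78 °C to rt; NaOH, H2O2
Reagents that add atoms: none
Why: Brown asymmetric γ‑alkoxyallylboration: the (Z)-alkoxyallylborane adds to propanal through a closed chair transition state, the Z geometry giving the syn (threo) C12/C13 pattern and the isopinocampheyl groups fixing the absolute sense.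

**Step 4**
Reactants: 12 (3S,4S)-4-(methoxymethoxy)hex-5-en-3-ol
Product: 13 (3S,4R)-4-bromo-3-(methoxymethoxy)hex-1-ene
Conditions: CBr4, PPh3, CH2Cl2, 0 °C to rt
Reagents that add atoms: carbon tetrabromide, BrC(Br)(Br)Br
Why: Appel bromination displaces the oxyphosphonium by SN2, inverting C13 to the (R)-bromide (erythro to the C12 oxygen).

**Step 5**
Reactants: 13 (3S,4R)-4-bromo-3-(methoxymethoxy)hex-1-ene
Product: 15 (3S,4R)-4-bromo-1-iodo-3-(methoxymethoxy)hexane, via alkyldisiamylborane 14 (not isolated)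
Conditions: disiamylborane (from BH3·THF and 2-methylbut-2-ene), THF, 0 °C; then I2, NaOMe, MeOH, 0 °C to rt
Reagents that add atoms: iodine, II
Why: Anti‑Markovnikov hydroboration of the terminal alkene by the bulky dialkylborane and base‑induced iodinolysis of the primary C–B bond give the primary iodide without touching a stereocentre.

**Step 6**
Reactants: 15 (3S,4R)-4-bromo-1-iodo-3-(methoxymethoxy)hexane
Product: 16 [(3S,4R)-4-bromo-3-(methoxymethoxy)hexyl]triphenylphosphonium iodide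
Conditions: PPh3, MeCN, 70 °C
Reagents that add atoms: triphenylphosphine, c1ccc(cc1)P(c1ccccc1)c1ccccc1
Why: SN2 quaternisation at the primary iodide, which is far faster than attack at the secondary bromide.

**Step 7**
Reactants: 16 [(3S,4R)-4-bromo-3-(methoxymethoxy)hexyl]triphenylphosphonium iodide; 7 2-[(2R,5R)-3-oxo-5-[(trityloxy)methyl]oxolan-2-yl]acetaldehyde
Product: 18 (2R,5R)-2-[(2Z,5S,6R)-6-bromo-5-(methoxymethoxy)oct-2-en-1-yl]-5-[(trityloxy)methyl]oxolan-3-one, via ylide 17 (not isolated)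
Conditions: 16, NaN(SiMe3)2, THF, −78 °C; then 7, −78 to 0 °C
Reagents that add atoms: none
Why: Salt‑free Wittig olefination of a non‑stabilised ylide with the aldehyde (faster than with the ketone) gives the (Z)-C9=C10 alkene through the kinetic cis‑oxaphosphetane.

**Step 8**
Reactants: 18 (2R,5R)-2-[(2Z,5S,6R)-6-bromo-5-(methoxymethoxy)oct-2-en-1-yl]-5-[(trityloxy)methyl]oxolan-3-one
Product: 20 (2R,3R,5R)-2-[(2Z,5S,6R)-6-bromo-5-(methoxymethoxy)oct-2-en-1-yl]-5-[(trityloxy)methyl]oxolan-3-yl acetate, via lithium alkoxide 19 (not isolated)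
Conditions: LiBH(s-Bu)3, THF, −78 °C; then Ac2O, 4-(dimethylamino)pyridine (cat.), −78 °C to rt
Reagents that add atoms: acetic anhydride, CC(=O)OC(C)=O
Why: Substrate‑controlled ketone reduction: the bulky hydride attacks opposite the two cis substituents at C4 and C7, giving the all‑cis C6 alkoxide 19, which is acetylated in the same flask.

**Step 9**
Reactants: 20 (2R,3R,5R)-2-[(2Z,5S,6R)-6-bromo-5-(methoxymethoxy)oct-2-en-1-yl]-5-[(trityloxy)methyl]oxolan-3-yl acetate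
Product: 21 (2R,3R,5R)-2-[(2Z,5S,6R)-6-bromo-5-hydroxyoct-2-en-1-yl]-5-(hydroxymethyl)oxolan-3-yl acetate
Conditions: ZnBr2, n-PrSH, CH2Cl2, 0 °C to rt
Reagents that add atoms: none
Why: Lewis acid/thiol deprotection: ZnBr2‑activated thiolysis cleaves the methoxymethyl acetal and the trityl ether, leaving acetate, bromide and alkene intact.

**Step 10**
Reactants: 21 (2R,3R,5R)-2-[(2Z,5S,6R)-6-bromo-5-hydroxyoct-2-en-1-yl]-5-(hydroxymethyl)oxolan-3-yl acetate
Product: 22 (2R,3R,5R)-2-{[(2S,3S,5S)-3-bromo-5-[(1R)-1-bromopropyl]oxolan-2-yl]methyl}-5-(hydroxymethyl)oxolan-3-yl acetate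
Conditions: N-bromosuccinimide, MeCN, 0 °C, dark
Reagents that add atoms: N-bromosuccinimide, O=C1CCC(=O)N1Br
Why: 5‑endo‑trig bromoetherification of the (Z)-homoallylic alcohol: anti addition of bromine and the C12 oxygen across the Z alkene sets C9/C10 (bromine cis to the C9 side chain), and the 2,5‑cis ring is the known outcome of halocyclisations of (Z)-homoallylic alcohols.

**Step 11**
Reactants: 22 (2R,3R,5R)-2-{[(2S,3S,5S)-3-bromo-5-[(1R)-1-bromopropyl]oxolan-2-yl]methyl}-5-(hydroxymethyl)oxolan-3-yl acetate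
Product: 23 (2R,3R,5R)-2-{[(2S,3S,5S)-3-bromo-5-[(1R)-1-bromopropyl]oxolan-2-yl]methyl}-5-formyloxolan-3-yl acetate
Conditions: Dess–Martin periodinane, CH2Cl2, 0 °C to rt
Reagents that add atoms: none
Why: Dess–Martin oxidation of the primary alcohol to the aldehyde under non‑basic conditions that do not epimerise C4.

**Step 12**
Reactants: 23 (2R,3R,5R)-2-{[(2S,3S,5S)-3-bromo-5-[(1R)-1-bromopropyl]oxolan-2-yl]methyl}-5-formyloxolan-3-yl acetate; 24 ethynylmagnesium bromide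
Product: 25 (2R,3R,5R)-2-{[(2S,3S,5S)-3-bromo-5-[(1R)-1-bromopropyl]oxolan-2-yl]methyl}-5-[(1R)-1-hydroxyprop-2-yn-1-yl]oxolan-3-yl acetate
Conditions: 24, MgBr2·OEt2, CH2Cl2/THF, −78 °C; H2O
Reagents that add atoms: none
Why: Chelation‑controlled (Cram chelate) Grignard addition: magnesium bridges the aldehyde and ring‑A oxygens and the acetylide attacks anti to C5, giving the threo (3R) propargylic alcohol.

**Step 13**
Reactants: 25 (2R,3R,5R)-2-{[(2S,3S,5S)-3-bromo-5-[(1R)-1-bromopropyl]oxolan-2-yl]methyl}-5-[(1R)-1-hydroxyprop-2-yn-1-yl]oxolan-3-yl acetate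
Product: 26 (2R,3R,5R)-5-[(1S)-1-bromoprop-2-yn-1-yl]-2-{[(2S,3S,5S)-3-bromo-5-[(1R)-1-bromopropyl]oxolan-2-yl]methyl}oxolan-3-yl acetate
Conditions: CBr4, PPh3, CH2Cl2, 0 °C
Reagents that add atoms: carbon tetrabromide, BrC(Br)(Br)Br
Why: Appel bromination of the propargylic alcohol by SN2 displacement inverts C3 to the (S)-bromide of the target.

**Compound list**
1 | furan | c1ccoc1 | starting material
2 | (R)-2-[(trityloxy)methyl]oxirane | C(OC[C@H]1CO1)(c1ccccc1)(c1ccccc1)c1ccccc1 | starting material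
3 | 2-furyllithium | [Li]c1ccco1 | intermediate
4 | (R)-1-(furan-2-yl)-3-(trityloxy)propan-2-ol | C(OC[C@H](O)Cc1ccco1)(c1ccccc1)(c1ccccc1)c1ccccc1 | intermediate
5 | 1-[(2R)-2-hydroxy-3-(trityloxy)propyl]-2,3,7-trioxabicyclo[2.2.1]hept-5-ene | C(OC[C@H](O)CC12OOC(C=C1)O2)(c1ccccc1)(c1ccccc1)c1ccccc1 | intermediate
6 | (2Z,6R)-6-hydroxy-4-oxo-7-(trityloxy)hept-2-enal | C(OC[C@H](O)CC(=O)/C=C\C=O)(c1ccccc1)(c1ccccc1)c1ccccc1 | intermediate
7 | 2-[(2R,5R)-3-oxo-5-[(trityloxy)methyl]oxolan-2-yl]acetaldehyde | C(OC[C@H]1CC(=O)[C@@H](CC=O)O1)(c1ccccc1)(c1ccccc1)c1ccccc1 | intermediate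
8 | allyl methoxymethyl ether | C=CCOCOC | starting material
9 | propanal | CCC=O | starting material
10 | [(Z)-3-(methoxymethoxy)prop-2-en-1-yl]lithium | [Li]C/C=C\OCOC | intermediate
11 | [(Z)-3-(methoxymethoxy)prop-2-en-1-yl]di[(+)-isopinocampheyl]borane | COCO/C=C\CB([C@H]1C[C@H]2C[C@@H]([C@@H]1C)C2(C)C)[C@H]1C[C@H]2C[C@@H]([C@@H]1C)C2(C)C | intermediate
12 | (3S,4S)-4-(methoxymethoxy)hex-5-en-3-ol | COCO[C@H]([C@@H](O)CC)C=C | intermediate
13 | (3S,4R)-4-bromo-3-(methoxymethoxy)hex-1-ene | COCO[C@H]([C@H](Br)CC)C=C | intermediate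
14 | [(3S,4R)-4-bromo-3-(methoxymethoxy)hexyl]bis(3-methylbutan-2-yl)borane | CC(C)C(C)B(CC[C@H](OCOC)[C@H](Br)CC)C(C)C(C)C | intermediate
15 | (3S,4R)-4-bromo-1-iodo-3-(methoxymethoxy)hexane | ICC[C@H](OCOC)[C@H](Br)CC | intermediate
16 | [(3S,4R)-4-bromo-3-(methoxymethoxy)hexyl]triphenylphosphonium iodide | [I-].COCO[C@@H](CC[P+](c1ccccc1)(c1ccccc1)c1ccccc1)[C@H](Br)CC | intermediate
17 | [(3S,4R)-4-bromo-3-(methoxymethoxy)hexylidene]triphenylphosphorane | COCO[C@@H](CC=P(c1ccccc1)(c1ccccc1)c1ccccc1)[C@H](Br)CC | intermediate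
18 | (2R,5R)-2-[(2Z,5S,6R)-6-bromo-5-(methoxymethoxy)oct-2-en-1-yl]-5-[(trityloxy)methyl]oxolan-3-one | C(OC[C@H]1CC(=O)[C@@H](C/C=C\C[C@H](OCOC)[C@H](Br)CC)O1)(c1ccccc1)(c1ccccc1)c1ccccc1 | intermediate
19 | lithium (2R,3R,5R)-2-[(2Z,5S,6R)-6-bromo-5-(methoxymethoxy)oct-2-en-1-yl]-5-[(trityloxy)methyl]oxolan-3-olate | C(OC[C@H]1C[C@@H]([O-])[C@@H](C/C=C\C[C@H](OCOC)[C@H](Br)CC)O1)(c1ccccc1)(c1ccccc1)c1ccccc1.[Li+] | intermediate
20 | (2R,3R,5R)-2-[(2Z,5S,6R)-6-bromo-5-(methoxymethoxy)oct-2-en-1-yl]-5-[(trityloxy)methyl]oxolan-3-yl acetate | C(OC[C@H]1C[C@@H](OC(C)=O)[C@@H](C/C=C\C[C@H](OCOC)[C@H](Br)CC)O1)(c1ccccc1)(c1ccccc1)c1ccccc1 | intermediate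
21 | (2R,3R,5R)-2-[(2Z,5S,6R)-6-bromo-5-hydroxyoct-2-en-1-yl]-5-(hydroxymethyl)oxolan-3-yl acetate | OC[C@H]1C[C@@H](OC(C)=O)[C@@H](C/C=C\C[C@H](O)[C@H](Br)CC)O1 | intermediate
22 | (2R,3R,5R)-2-{[(2S,3S,5S)-3-bromo-5-[(1R)-1-bromopropyl]oxolan-2-yl]methyl}-5-(hydroxymethyl)oxolan-3-yl acetate | OC[C@H]1C[C@@H](OC(C)=O)[C@@H](C[C@@H]2O[C@H]([C@H](Br)CC)C[C@@H]2Br)O1 | intermediate
23 | (2R,3R,5R)-2-{[(2S,3S,5S)-3-bromo-5-[(1R)-1-bromopropyl]oxolan-2-yl]methyl}-5-formyloxolan-3-yl acetate | O=C[C@H]1C[C@@H](OC(C)=O)[C@@H](C[C@@H]2O[C@H]([C@H](Br)CC)C[C@@H]2Br)O1 | intermediate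
24 | ethynylmagnesium bromide | C#C[Mg]Br | starting material
25 | (2R,3R,5R)-2-{[(2S,3S,5S)-3-bromo-5-[(1R)-1-bromopropyl]oxolan-2-yl]methyl}-5-[(1R)-1-hydroxyprop-2-yn-1-yl]oxolan-3-yl acetate | C#C[C@@H](O)[C@H]1C[C@@H](OC(C)=O)[C@@H](C[C@@H]2O[C@H]([C@H](Br)CC)C[C@@H]2Br)O1 | intermediate
26 | (2R,3R,5R)-5-[(1S)-1-bromoprop-2-yn-1-yl]-2-{[(2S,3S,5S)-3-bromo-5-[(1R)-1-bromopropyl]oxolan-2-yl]methyl}oxolan-3-yl acetate | C#C[C@H](Br)[C@H]1C[C@@H](OC(C)=O)[C@@H](C[C@@H]2O[C@H]([C@H](Br)CC)C[C@@H]2Br)O1 | target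

**Totals**
Total step count: 13. Longest linear sequence: 11 steps (8/9 to 26 through steps 3–13); the furan branch is 9 steps.

**Three steps most likely to fail**

Step 2 (key dearomatisation). Keto‑aldehyde 7 may be too labile, or the 2,5‑cis:trans ratio too low, to carry into the basic Wittig step. The fallback sets out from 4 and moves to the acid/lactone oxidation level. Photooxygenation of 4 in the presence of i-Pr2NEt fragments endoperoxide 5 to the 4‑oxo‑2‑enoic acid, which closes by oxa‑Michael addition to 2-[(2R,5R)-3-oxo-5-[(trityloxy)methyl]oxolan-2-yl]acetic acid F1. NaBH4 then p‑toluenesulfonic acid gives the cis‑fused lactone (3aR,5R,6aR)-5-[(trityloxy)methyl]tetrahydrofuro[3,2-b]furan-2(3H)-one F2, where the unwanted diastereomer can be removed by crystallisation. (i-Bu)2AlH at −78 °C gives the lactol (3aR,5R,6aR)-5-[(trityloxy)methyl]hexahydrofuro[3,2-b]furan-2-ol F3. Wittig reaction with ylide 17 gives (2R,3R,5R)-2-[(2Z,5S,6R)-6-bromo-5-(methoxymethoxy)oct-2-en-1-yl]-5-[(trityloxy)methyl]oxolan-3-ol F4, and Ac2O/pyridine brings the route back at 20. This also removes the base‑sensitive keto‑aldehyde from the Wittig step.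

Step 10 (ring B). The ring‑A ether oxygen may compete for the bromonium ion, or the 2,5‑trans ring may form. The fallback sets out from 21 and replaces bromoetherification by a stereospecific epoxide opening with late double bromination. Thiyl‑radical isomerisation (diphenyl disulfide cat., light; Z isomer recycled) gives (2R,3R,5R)-2-[(2E,5S,6R)-6-bromo-5-hydroxyoct-2-en-1-yl]-5-(hydroxymethyl)oxolan-3-yl acetate F5. Epoxidation with the D‑fructose‑derived ketone catalyst 1,2:4,5-di-O-isopropylidene-β-D-erythro-2,3-hexodiulo-2,6-pyranose and KHSO5 (NaHCO3 buffer, pH 8) gives (2R,3R,5R)-2-{[(2R,3R)-3-[(2S,3R)-3-bromo-2-hydroxypentyl]oxiran-2-yl]methyl}-5-(hydroxymethyl)oxolan-3-yl acetate F6. Camphorsulfonic acid (cat.) triggers 5‑endo opening at C9 with inversion to (2R,3R,5R)-2-{[(2S,3R,5S)-5-[(1R)-1-bromopropyl]-3-hydroxyoxolan-2-yl]methyl}-5-(hydroxymethyl)oxolan-3-yl acetate F7. Selective oxidation of the primary alcohol (2,2,6,6-tetramethylpiperidin-1-oxyl cat., PhI(OAc)2) gives (2R,3R,5R)-2-{[(2S,3R,5S)-5-[(1R)-1-bromopropyl]-3-hydroxyoxolan-2-yl]methyl}-5-formyloxolan-3-yl acetate F8. Excess 24 with MgBr2·OEt2 gives (2R,3R,5R)-2-{[(2S,3R,5S)-5-[(1R)-1-bromopropyl]-3-hydroxyoxolan-2-yl]methyl}-5-[(1R)-1-hydroxyprop-2-yn-1-yl]oxolan-3-yl acetate F9. A double Appel reaction (CBr4, PPh3) inverts C3 and C10 together and comes back to the route at 26.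

Step 12 (C3 configuration). Chelation control may give a poor threo:erythro ratio. The fallback sets out from the C3‑epimeric mixture of 25 and switches to reagent control. Dess–Martin oxidation gives the ynone (2R,3R,5R)-2-{[(2S,3S,5S)-3-bromo-5-[(1R)-1-bromopropyl]oxolan-2-yl]methyl}-5-propioloyloxolan-3-yl acetate F10. Reduction with catecholborane and (S)-1-methyl-3,3-diphenyltetrahydro-1H,3H-pyrrolo[1,2-c][1,3,2]oxazaborole (cat.) at −78 °C returns to the route at 25 as the single (3R) alcohol.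

**Further compounds**
F1 | step 2 | 2-[(2R,5R)-3-oxo-5-[(trityloxy)methyl]oxolan-2-yl]acetic acid | C(OC[C@H]1CC(=O)[C@@H](CC(O)=O)O1)(c1ccccc1)(c1ccccc1)c1ccccc1
F2 | step 2 | (3aR,5R,6aR)-5-[(trityloxy)methyl]tetrahydrofuro[3,2-b]furan-2(3H)-one | C(OC[C@H]1C[C@H]2OC(=O)C[C@H]2O1)(c1ccccc1)(c1ccccc1)c1ccccc1
F3 | step 2 | (3aR,5R,6aR)-5-[(trityloxy)methyl]hexahydrofuro[3,2-b]furan-2-ol | C(OC[C@H]1C[C@H]2OC(O)C[C@H]2O1)(c1ccccc1)(c1ccccc1)c1ccccc1
F4 | step 2 | (2R,3R,5R)-2-[(2Z,5S,6R)-6-bromo-5-(methoxymethoxy)oct-2-en-1-yl]-5-[(trityloxy)methyl]oxolan-3-ol | C(OC[C@H]1C[C@@H](O)[C@@H](C/C=C\C[C@H](OCOC)[C@H](Br)CC)O1)(c1ccccc1)(c1ccccc1)c1ccccc1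
F5 | step 10 | (2R,3R,5R)-2-[(2E,5S,6R)-6-bromo-5-hydroxyoct-2-en-1-yl]-5-(hydroxymethyl)oxolan-3-yl acetate | OC[C@H]1C[C@@H](OC(C)=O)[C@@H](C/C=C/C[C@H](O)[C@H](Br)CC)O1
F6 | step 10 | (2R,3R,5R)-2-{[(2R,3R)-3-[(2S,3R)-3-bromo-2-hydroxypentyl]oxiran-2-yl]methyl}-5-(hydroxymethyl)oxolan-3-yl acetate | OC[C@H]1C[C@@H](OC(C)=O)[C@@H](C[C@H]2O[C@@H]2C[C@H](O)[C@H](Br)CC)O1
F7 | step 10 | (2R,3R,5R)-2-{[(2S,3R,5S)-5-[(1R)-1-bromopropyl]-3-hydroxyoxolan-2-yl]methyl}-5-(hydroxymethyl)oxolan-3-yl acetate | OC[C@H]1C[C@@H](OC(C)=O)[C@@H](C[C@@H]2O[C@H]([C@H](Br)CC)C[C@H]2O)O1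
F8 | step 10 | (2R,3R,5R)-2-{[(2S,3R,5S)-5-[(1R)-1-bromopropyl]-3-hydroxyoxolan-2-yl]methyl}-5-formyloxolan-3-yl acetate | O=C[C@H]1C[C@@H](OC(C)=O)[C@@H](C[C@@H]2O[C@H]([C@H](Br)CC)C[C@H]2O)O1
F9 | step 10 | (2R,3R,5R)-2-{[(2S,3R,5S)-5-[(1R)-1-bromopropyl]-3-hydroxyoxolan-2-yl]methyl}-5-[(1R)-1-hydroxyprop-2-yn-1-yl]oxolan-3-yl acetate | C#C[C@@H](O)[C@H]1C[C@@H](OC(C)=O)[C@@H](C[C@@H]2O[C@H]([C@H](Br)CC)C[C@H]2O)O1
F10 | step 12 | (2R,3R,5R)-2-{[(2S,3S,5S)-3-bromo-5-[(1R)-1-bromopropyl]oxolan-2-yl]methyl}-5-propioloyloxolan-3-yl acetate | C#CC(=O)[C@H]1C[C@@H](OC(C)=O)[C@@H](C[C@@H]2O[C@H]([C@H](Br)CC)C[C@@H]2Br)O1
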